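**Retrosynthetic overview**

1. Numbering: C1 = ring-fusion C(CH3), C2 = CH(OAc), C3 = CH2, C4 = C(OH)(iPr), C5 = ring-fusion CH, C6 = CH(O-anisoyl), C7 = CH2, C8 = C(CH3)=, C9 = CH=, C10 = CH2; ring A = C1–C5, ring B = C1, C5–C10; β = face of the C1 methyl.
2. Feature: ring B is the C1–C5 edge of ring A plus the chain C6–C10, which is a 4-methylcyclopentane-1,3-dione with its C6–C10 bond cut (O on C6, carbonyl handle on C9 beside C8–CH3).
3. Late disconnections: C2 acetate and C6 anisate (staged acylation); C4–iPr (organocerium on the C4 ketone, α face); C8=C9 (C9 enol triflate, reduction); C2–H and C6–H (hydride handed over from the 4β-oxygen).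
4. Ring B: retro-aldol cleavage of C6–C10 in a cyclobutanol that carries the C9 ketone, then epimerisation of C5 to the trans fusion.
5. Key disconnection: C5–C6 and C1–C10 by [2+2] photocycloaddition of (S)-4-silyloxy-2-methylcyclopent-2-enone with 3-benzyloxy-5-methylcyclopent-2-enone; ring order: ring A (Piancatelli), then cyclobutane, then ring B.

Key step: step 7

Remark: the dione partner is used as its benzyl enol ether, so that its methyl group is placed regiospecifically by α′-alkylation and the cyclobutanol is later freed by hydrogenolysis; basic ester cleavage would eliminate the C4 oxygen β to the C2 ketone.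
Remark: intermediates are named with the numbering above; C8 is α to the C9 ketone and is carried as a mixture of epimers in compounds 8 to 18 until it becomes sp2 in step 16.
Assumption: a first screen finds a lipase that acetylates the (R)-enantiomer of 3 faster, so the unreacted alcohol is (S).

**Route**

Step 1
Reactants: 1 1-(furan-2-yl)ethanol (racemic)
Product: 2 trans-4-hydroxy-5-methylcyclopent-2-enone (racemic)
Conditions: ZnCl2 (cat.), dioxane–H2O, reflux
Reagents that add atoms: water, O
Why: Piancatelli rearrangement, in which acid ionises the furylcarbinol, water adds to the furan and the ring-opened pentadienyl cation closes by conrotatory 4π electrocyclisation, which places OH and methyl trans.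

Step 2
Reactants: 2 trans-4-hydroxy-5-methylcyclopent-2-enone
Product: 3 4-hydroxy-2-methylcyclopent-2-enone (racemic)
Conditions: KH2PO4/K2HPO4 buffer (pH 8), dioxane–H2O, 60 °C
Reagents that add atoms: water, O
Why: The known isomerisation of 4-hydroxy-5-alkyl- to 4-hydroxy-2-alkylcyclopentenones by conjugate hydration and E1cB loss of the original hydroxyl gives the more substituted enone, with the new carbinol centre racemic.

Step 3
Reactants: 3 4-hydroxy-2-methylcyclopent-2-enone (racemic)
Product: 4 (S)-4-hydroxy-2-methylcyclopent-2-enone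
Conditions: immobilised lipase (picked from a panel to leave the (S)-alcohol), vinyl acetate, MTBE, 30 °C, stopped just past half conversion
Reagents that add atoms: none
Why: Lipase-catalysed kinetic resolution by transesterification should acetylate the (R)-alcohol and leave the (S)-alcohol, whose centre later controls C1.

Step 4
Reactants: 4 (S)-4-hydroxy-2-methylcyclopent-2-enone
Product: 5 (S)-4-(tert-butyldimethylsilyloxy)-2-methylcyclopent-2-enone
Conditions: TBSCl, imidazole, DMF, 0 °C to rt
Reagents that add atoms: tert-butyldimethylsilyl chloride, CC(C)(C)[Si](C)(C)Cl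
Why: Standard silylation of a secondary alcohol installs the bulky group that shields one face of the enone; the stereocentre is untouched.

Step 5
Reactants: 6 cyclopentane-1,3-dione
Product: 7 3-(benzyloxy)cyclopent-2-enone
Conditions: BnOH, TsOH·H2O (cat.), toluene, reflux, Dean–Stark trap
Reagents that add atoms: benzyl alcohol, OCc1ccccc1
Why: Acid-catalysed enol etherification of a symmetric 1,3-dione with azeotropic removal of water gives the vinylogous ester without any regiochemical question.

Step 6
Reactants: 7 3-(benzyloxy)cyclopent-2-enone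
Product: 8 3-(benzyloxy)-5-methylcyclopent-2-enone (racemic)
Conditions: LiN(iPr)2, THF, −78 °C; then MeI, −78 to −20 °C
Reagents that add atoms: iodomethane, CI
Why: Stork–Danheiser-type kinetic α′-deprotonation of the vinylogous ester and methylation put the methyl group next to the carbonyl, so the future C8–CH3 sits beside C9 and away from the oxygen-bearing C6.

Step 7
Reactants: 5 (S)-4-(tert-butyldimethylsilyloxy)-2-methylcyclopent-2-enone; 8 3-(benzyloxy)-5-methylcyclopent-2-enone
Product: 9 cis-anti-cis photoadduct: cyclobutane C1–C5–C6–C10 between ring A and the second five-membered ring, with 2,9-dione, 4β-OTBS, 6-OBn, 1β-CH3, 8-CH3, 5β-H, and C6 and C10 on the α face of ring A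
Conditions: hν (350–366 nm, uranium-glass filter or 365 nm LEDs), 8 (6 equiv, excess recovered), degassed CH2Cl2, −30 °C
Reagents that add atoms: none
Why: Proposed new method: excitation of 5 in its n,π* band, where 8 is almost transparent, gives after intersystem crossing the enone triplet, which adds to the electron-rich C6=C10 bond of ground-state 8 through a triplet 1,4-biradical; the closest known reaction type is the [2+2] photocycloaddition of cyclopentenones with enol ethers and the De Mayo sequence of 1,3-dione enol derivatives, extended here to a partner that is itself an enone. The four-membered ring C1–C5–C6–C10 closes by recombination of the biradical after spin inversion, suprafacially on both alkenes, so it is cis-fused to both five-membered rings. C1 and C5 are set by approach of 8 anti to the C4 silyloxy group (C6 and C10 α, C1–CH3 and H5 β), and C6 and C10 by the enforced cis fusion together with the anti placement of the two five-membered rings across the cyclobutane, which keeps them apart. The step needs the C5–C6/C1–C10 orientation, formation of the mixed adduct in preference to dimers of 5, and anti facial selectivity. The first should follow from pairing of the donor-bearing C6 with the β-carbon C5 of the excited enone and of the nucleophilic C10 with its α-carbon C1, the second from exciting only 5 in the presence of a sixfold excess of 8, and the third from the bulky silyloxy group next to C5. Both C8 epimers are expected and are carried on together.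

Step 8
Reactants: 9 photoadduct
Product: 10 4β-hydroxy photoadduct (2,9-dione, 6-OBn)
Conditions: 48% aq. HF, MeCN, 0 °C to rt
Reagents that add atoms: none
Why: Acidic fluoride cleavage of the silyl ether frees the 4β-hydroxyl without base, so the β-hydroxy ketone does not eliminate.

Step 9
Reactants: 10 4β-hydroxy photoadduct
Product: 11 2α,4β-dihydroxy-9-ketone (6-OBn, tricyclic)
Conditions: Me4NBH(OAc)3 (5 equiv), MeCN–AcOH (1:1), −30 to −10 °C
Reagents that add atoms: none
Why: In this hydroxyl-directed triacetoxyborohydride reduction (Evans–Saksena type) the 4β-hydroxyl exchanges onto boron and hands hydride to the β face of the C2 ketone across ring A, which sets the 2α-alcohol (trans-1,3-diol), while the C9 ketone has no β-hydroxyl and is left alone.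

Step 10
Reactants: 11 2α,4β-dihydroxy-9-ketone
Product: 12 4β-(benzyloxycarbonyloxy)-2α-hydroxy-9-ketone (6-OBn, tricyclic)
Conditions: CbzCl (1.2 equiv), pyridine, DMAP (cat.), CH2Cl2, −20 to 0 °C
Reagents that add atoms: benzyl chloroformate, O=C(Cl)OCc1ccccc1
Why: Selective acylation should take the exposed exo 4β-hydroxyl, because the 2α-hydroxyl is neopentyl and lies on the concave face beside the cyclobutane.

Step 11
Reactants: 12 4β-(benzyloxycarbonyloxy)-2α-hydroxy-9-ketone
Product: 13 2α-(tert-butyldimethylsilyloxy)-4β-(benzyloxycarbonyloxy)-9-ketone (6-OBn, tricyclic)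
Conditions: TBSOTf, 2,6-lutidine, CH2Cl2, −78 to −20 °C
Reagents that add atoms: tert-butyldimethylsilyl trifluoromethanesulfonate, CC(C)(C)[Si](C)(C)OS(=O)(=O)C(F)(F)F
Why: The silyl triflate silylates the hindered 2α-hydroxyl at low temperature, where the weak base does not enolise the C9 ketone, and gives C2 a group that lasts to the end of the route.

Step 12
Reactants: 13 2α-(tert-butyldimethylsilyloxy)-4β-(benzyloxycarbonyloxy)-9-ketone
Product: 15 cis-fused 4β-hydroxy-2α-(tert-butyldimethylsilyloxy)-1β,8-dimethylhydroazulene-6,9-dione (5β-H), via cyclobutanol 14 (not isolated)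
Conditions: H2 (1 atm), Pd(OH)2/C, EtOAc, rt; filter, then stir with silica gel in CH2Cl2 if fragmentation is incomplete
Reagents that add atoms: none
Why: Hydrogenolysis removes the benzyl ether and the benzyl carbonate (which loses CO2) under neutral conditions, and the strained tertiary cyclobutanol so freed is a β-hydroxy ketone that opens by retro-aldol cleavage of C6–C10 (De Mayo fragmentation) to ring B without base, C5 keeping its β-hydrogen.

Step 13
Reactants: 15 cis-fused 6,9-dione
Product: 16 trans-fused 4β-hydroxy-2α-(tert-butyldimethylsilyloxy)-1β,8-dimethylhydroazulene-6,9-dione (5α-H)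
Conditions: K2CO3 (0.5 equiv), MeOH, 0 °C to rt
Reagents that add atoms: none
Why: Base-catalysed epimerisation through the C5 enolate of the C6 ketone should set H5 α under thermodynamic control, since the free C4 hydroxyl is a poor leaving group (reprotonation outruns E1cB loss of water) and the trans fusion takes ring B off the concave α face that carries the 2α-silyloxy group.

Step 14
Reactants: 16 trans-fused 6,9-dione
Product: 17 4β-acetoxy-6α-hydroxy-2α-(tert-butyldimethylsilyloxy)-1β,8-dimethyl-trans-hydroazulen-9-one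
Conditions: MeCHO (8 equiv), SmI2 (0.3 equiv), THF, −10 °C
Reagents that add atoms: acetaldehyde, CC=O
Why: In this Evans–Tishchenko reduction the hemiacetal formed from the 4β-hydroxyl and acetaldehyde transfers hydride within a samarium-bridged chair to the β (axial) face of the C6 ketone, which gives the anti-1,3 (6α) alcohol, leaves the directing oxygen as its acetate and spares the C9 ketone.

Step 15
Reactants: 17 4β-acetoxy-6α-hydroxy-9-ketone
Product: 18 4β-acetoxy-6α-(triethylsilyloxy)-2α-(tert-butyldimethylsilyloxy)-1β,8-dimethyl-trans-hydroazulen-9-one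
Conditions: TESOTf, 2,6-lutidine, CH2Cl2, −78 °C
Reagents that add atoms: triethylsilyl trifluoromethanesulfonate, CC[Si](CC)(CC)OS(=O)(=O)C(F)(F)F
Why: Fast silylation of the only free hydroxyl at low temperature avoids 1,3-acetyl migration and gives C6 a silyl group more labile than the one on C2.

Step 16
Reactants: 18 6α-(triethylsilyloxy)-9-ketone
Product: 19 C8=C9 enol triflate (9-trifluoromethanesulfonyloxy, 8-CH3; 2α-OTBS, 4β-OAc, 6α-OTES)
Conditions: Tf2O, 2,6-di-tert-butyl-4-methylpyridine, CH2Cl2, 0 °C to rt
Reagents that add atoms: trifluoromethanesulfonic anhydride, O=S(=O)(OS(=O)(=O)C(F)(F)F)C(F)(F)F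
Why: Enol triflate formation with Tf2O and a hindered pyridine base favours the more substituted C8=C9 isomer, helped by the neopentyl position of C10, and removes the labile C8 stereocentre.

Step 17
Reactants: 19 C8=C9 enol triflate
Product: 20 4β-acetoxy-6α-(triethylsilyloxy)-2α-(tert-butyldimethylsilyloxy)-1β,8-dimethyl-trans-hydroazul-8-ene
Conditions: Pd(OAc)2 (5 mol %), PPh3, HCO2H, Bu3N, DMF, 60 °C
Reagents that add atoms: none
Why: Palladium-catalysed formate reduction of the enol triflate (oxidative addition, decarboxylation of the formate, C–H reductive elimination) gives the trisubstituted C8=C9 alkene without moving the double bond.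

Step 18
Reactants: 20 4β-acetate
Product: 21 4β-hydroxy-6α-(triethylsilyloxy)-2α-(tert-butyldimethylsilyloxy)-1β,8-dimethyl-trans-hydroazul-8-ene
Conditions: iBu2AlH (3 equiv), CH2Cl2, −78 to −40 °C; aq. potassium sodium tartrate (KNaC4H4O6)
Reagents that add atoms: none
Why: Reductive cleavage of the acetate at low temperature frees the C4 hydroxyl without an alkoxide base, which could move the C6 silyl group to O4.

Step 19
Reactants: 21 4β-alcohol
Product: 22 6α-(triethylsilyloxy)-2α-(tert-butyldimethylsilyloxy)-1β,8-dimethyl-trans-hydroazul-8-en-4-one (5α-H)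
Conditions: Dess–Martin periodinane, pyridine, CH2Cl2, 0 °C to rt
Reagents that add atoms: none
Why: Buffered Dess–Martin oxidation gives the C4 ketone under neutral conditions, so the C5 centre and both β-silyloxy groups survive.

Step 20
Reactants: 22 C4 ketone; 23 isopropylmagnesium chloride
Product: 24 4β-hydroxy-4α-isopropyl-6α-(triethylsilyloxy)-2α-(tert-butyldimethylsilyloxy)-1β,8-dimethyl-trans-hydroazul-8-ene
Conditions: CeCl3 (anhydrous, 4 equiv), 23 (4 equiv), THF, −78 to −40 °C
Reagents that add atoms: none
Why: Organocerium addition to the ketone holds back enolisation, β-elimination and β-hydride reduction, and attack anti to the C5–C6 bond, from the α face, should set C4 with OH β and isopropyl α.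

Step 21
Reactants: 24 bis-silyl ether
Product: 25 4β,6α-dihydroxy-4α-isopropyl-2α-(tert-butyldimethylsilyloxy)-1β,8-dimethyl-trans-hydroazul-8-ene
Conditions: PPTS (cat.), MeOH, 0 °C to rt
Reagents that add atoms: none
Why: Mild acid methanolysis cleaves the triethylsilyl ether selectively, the tert-butyldimethylsilyl ether on the neopentyl C2 oxygen being far slower.

Step 22
Reactants: 25 6α-alcohol; 26 4-methoxybenzoyl chloride
Product: 27 6α-(4-methoxybenzoyloxy)-4β-hydroxy-4α-isopropyl-2α-(tert-butyldimethylsilyloxy)-1β,8-dimethyl-trans-hydroazul-8-ene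
Conditions: pyridine, DMAP, CH2Cl2, 0 to 40 °C
Reagents that add atoms: none
Why: DMAP-catalysed acylation takes the only secondary hydroxyl, the hindered tertiary C4 hydroxyl being inert under these conditions.

Step 23
Reactants: 27 6α-anisate
Product: 28 6α-(4-methoxybenzoyloxy)-2α,4β-dihydroxy-4α-isopropyl-1β,8-dimethyl-trans-hydroazul-8-ene
Conditions: HF·pyridine, pyridine, THF, 0 °C to rt
Reagents that add atoms: none
Why: Buffered fluoride desilylation frees the 2α-hydroxyl without touching the aryl ester, the tertiary alcohol or the alkene.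

Step 24
Reactants: 28 2α-alcohol
Product: 29 target, 2α-acetoxy-6α-(4-methoxybenzoyloxy)-4β-hydroxy-4α-isopropyl-1β,8-dimethyl-trans-hydroazul-8-ene
Conditions: Ac2O, pyridine, DMAP (cat.), CH2Cl2, rt
Reagents that add atoms: acetic anhydride, CC(=O)OC(C)=O
Why: Acetylation of the remaining secondary hydroxyl completes the target, the tertiary C4 hydroxyl staying free.

**Compound list**

1 | 1-(furan-2-yl)ethanol (racemic) | CC(O)c1ccco1 | starting material
2 | trans-4-hydroxy-5-methylcyclopent-2-enone (racemic, one enantiomer drawn) | C[C@H]1[C@H](O)C=CC1=O | intermediate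
3 | 4-hydroxy-2-methylcyclopent-2-enone (racemic) | CC1=CC(O)CC1=O | intermediate
4 | (S)-4-hydroxy-2-methylcyclopent-2-enone | CC1=C[C@@H](O)CC1=O | intermediate
5 | (S)-4-(tert-butyldimethylsilyloxy)-2-methylcyclopent-2-enone | CC1=C[C@@H](O[Si](C)(C)C(C)(C)C)CC1=O | intermediate
6 | cyclopentane-1,3-dione | O=C1CCC(=O)C1 | starting material
7 | 3-(benzyloxy)cyclopent-2-enone | O=C1C=C(OCc2ccccc2)CC1 | intermediate
8 | 3-(benzyloxy)-5-methylcyclopent-2-enone (racemic) | CC1CC(OCc2ccccc2)=CC1=O | intermediate
9 | cis-anti-cis photoadduct, 2,9-dione, 4β-OTBS, 6-OBn (C8 epimers) | C[C@]12C(=O)C[C@H](O[Si](C)(C)C(C)(C)C)[C@H]1[C@]3(OCc4ccccc4)CC(C)C(=O)[C@H]23 | intermediate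
10 | 4β-hydroxy photoadduct, 2,9-dione, 6-OBn | C[C@]12C(=O)C[C@H](O)[C@H]1[C@]3(OCc4ccccc4)CC(C)C(=O)[C@H]23 | intermediate
11 | 2α,4β-dihydroxy-9-ketone, 6-OBn (tricyclic) | C[C@]12[C@@H](O)C[C@H](O)[C@H]1[C@]3(OCc4ccccc4)CC(C)C(=O)[C@H]23 | intermediate
12 | 4β-(benzyloxycarbonyloxy)-2α-hydroxy-9-ketone, 6-OBn (tricyclic) | C[C@]12[C@@H](O)C[C@H](OC(=O)OCc5ccccc5)[C@H]1[C@]3(OCc4ccccc4)CC(C)C(=O)[C@H]23 | intermediate
13 | 2α-OTBS-4β-(benzyloxycarbonyloxy)-9-ketone, 6-OBn (tricyclic) | C[C@]12[C@@H](O[Si](C)(C)C(C)(C)C)C[C@H](OC(=O)OCc5ccccc5)[C@H]1[C@]3(OCc4ccccc4)CC(C)C(=O)[C@H]23 | intermediate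
14 | cyclobutanol, 2α-OTBS-4β,6-dihydroxy-9-ketone (tricyclic, not isolated) | C[C@]12[C@@H](O[Si](C)(C)C(C)(C)C)C[C@H](O)[C@H]1[C@]3(O)CC(C)C(=O)[C@H]23 | intermediate
15 | cis-fused 4β-hydroxy-2α-OTBS-hydroazulene-6,9-dione (5β-H) | O=C2CC(C)C(=O)C[C@@]3(C)[C@@H](O[Si](C)(C)C(C)(C)C)C[C@H](O)[C@@H]23 | intermediate
16 | trans-fused 4β-hydroxy-2α-OTBS-hydroazulene-6,9-dione (5α-H) | O=C2CC(C)C(=O)C[C@@]3(C)[C@@H](O[Si](C)(C)C(C)(C)C)C[C@H](O)[C@H]23 | intermediate
17 | 4β-acetoxy-6α-hydroxy-2α-OTBS-trans-hydroazulen-9-one | O[C@H]2CC(C)C(=O)C[C@@]3(C)[C@@H](O[Si](C)(C)C(C)(C)C)C[C@H](OC(C)=O)[C@H]23 | intermediate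
18 | 4β-acetoxy-6α-OTES-2α-OTBS-trans-hydroazulen-9-one | CC[Si](CC)(CC)O[C@H]2CC(C)C(=O)C[C@@]3(C)[C@@H](O[Si](C)(C)C(C)(C)C)C[C@H](OC(C)=O)[C@H]23 | intermediate
19 | C8=C9 enol triflate, 4β-OAc, 6α-OTES, 2α-OTBS | CC[Si](CC)(CC)O[C@H]2CC(C)=C(OS(=O)(=O)C(F)(F)F)C[C@@]3(C)[C@@H](O[Si](C)(C)C(C)(C)C)C[C@H](OC(C)=O)[C@H]23 | intermediate
20 | 4β-acetoxy-6α-OTES-2α-OTBS-trans-hydroazul-8-ene | CC[Si](CC)(CC)O[C@H]2CC(C)=CC[C@@]3(C)[C@@H](O[Si](C)(C)C(C)(C)C)C[C@H](OC(C)=O)[C@H]23 | intermediate
21 | 4β-hydroxy-6α-OTES-2α-OTBS-trans-hydroazul-8-ene | CC[Si](CC)(CC)O[C@H]2CC(C)=CC[C@@]3(C)[C@@H](O[Si](C)(C)C(C)(C)C)C[C@H](O)[C@H]23 | intermediate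
22 | 6α-OTES-2α-OTBS-trans-hydroazul-8-en-4-one | CC[Si](CC)(CC)O[C@H]2CC(C)=CC[C@@]3(C)[C@@H](O[Si](C)(C)C(C)(C)C)CC(=O)[C@H]23 | intermediate
23 | isopropylmagnesium chloride | CC(C)[Mg]Cl | starting material
24 | 4β-hydroxy-4α-isopropyl-6α-OTES-2α-OTBS-trans-hydroazul-8-ene | CC[Si](CC)(CC)O[C@H]2CC(C)=CC[C@@]3(C)[C@@H](O[Si](C)(C)C(C)(C)C)C[C@@](O)(C(C)C)[C@H]23 | intermediate
25 | 4β,6α-dihydroxy-4α-isopropyl-2α-OTBS-trans-hydroazul-8-ene | O[C@H]2CC(C)=CC[C@@]3(C)[C@@H](O[Si](C)(C)C(C)(C)C)C[C@@](O)(C(C)C)[C@H]23 | intermediate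
26 | 4-methoxybenzoyl chloride | COc1ccc(C(Cl)=O)cc1 | starting material
27 | 6α-(4-methoxybenzoyloxy)-4β-hydroxy-4α-isopropyl-2α-OTBS-trans-hydroazul-8-ene | COc1ccc(C(=O)O[C@H]2CC(C)=CC[C@@]3(C)[C@@H](O[Si](C)(C)C(C)(C)C)C[C@@](O)(C(C)C)[C@H]23)cc1 | intermediate
28 | 6α-(4-methoxybenzoyloxy)-2α,4β-dihydroxy-4α-isopropyl-trans-hydroazul-8-ene | COc1ccc(C(=O)O[C@H]2CC(C)=CC[C@@]3(C)[C@@H](O)C[C@@](O)(C(C)C)[C@H]23)cc1 | intermediate
29 | CNP0171090.1 | COc1ccc(C(=O)O[C@H]2CC(C)=CC[C@@]3(C)[C@@H](OC(C)=O)C[C@@](O)(C(C)C)[C@H]23)cc1 | target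

**Step count and risks**

Total step count: 24. Longest linear sequence: 22 steps (steps 1–4, then 7–24).

Steps most likely to fail:

1. Step 7 (proposed new method). Excited 5 may dimerise, pass its energy to 8, or add with the reverse orientation, so that too little of the crossed adduct forms. The fallback uses known chemistry, sets out from 8 (5 is used unchanged) and returns to the route at 9. The carbonyl of 8 is reduced with iBu2AlH (CH2Cl2, −78 °C, work-up with aqueous KNaC4H4O6, no acid) to 3-(benzyloxy)-5-methylcyclopent-2-en-1-ol F1. This is silylated at once (Et3SiCl, imidazole, DMF) to its triethylsilyl ether F2, a plain 1-alkoxycyclopentene that does not absorb above 300 nm. Irradiation of 5 with an excess of F2 (350 nm, CH2Cl2, −30 °C) is the established enone–enol ether [2+2] photocycloaddition, in which the alkoxy-bearing carbon bonds to the enone β-carbon, and should give the 9-triethylsilyloxy cyclobutane F3. Selective removal of the triethylsilyl group (PPTS, MeOH, 0 °C) gives the C9 alcohol F4, and Dess–Martin oxidation of it gives 9.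

2. Step 13. The equilibrium may not favour the trans fusion, and the β-hydroxy ketone may lose water by E1cB elimination. The fallback sets out from 15 and returns at 16. Me3SiOTf and Et3N (CH2Cl2, 0 °C) convert 15 into the tris(trimethylsilyl) derivative F5 (4-O-silyl ether, C5=C6 and C8=C9 silyl enol ethers) without a free enolate. Hydrolysis with dilute HCl in THF at −20 °C should protonate C5 from the α face, anti to the C1 methyl and the 4β-silyloxy group, and free the C4 hydroxyl and the C9 ketone, so that 16 is reached under kinetic control. Material silylated toward C7 returns 15 and is recycled.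

3. Step 20. β-Hydride reduction and enolisation, followed by loss of a β-silyloxy group, may compete with addition of the branched nucleophile to the hindered ketone. The fallback sets out from 22 and returns at 24. Isopropenylmagnesium bromide with CeCl3 (THF, −78 °C), a smaller vinylic nucleophile that cannot act as a hydride donor, adds to the C4 ketone from the α face to give the isopropenyl carbinol F6. Hydrogenation of its 1,1-disubstituted alkene with RhCl(PPh3)3 and H2 (benzene, rt), which should leave the trisubstituted C8=C9 bond, gives 24.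

**Further compounds**

F1 | step 7 | 3-(benzyloxy)-5-methylcyclopent-2-en-1-ol | CC1CC(OCc2ccccc2)=CC1O
F2 | step 7 | 3-(benzyloxy)-5-methyl-1-(triethylsilyloxy)cyclopent-2-ene | CC[Si](CC)(CC)OC1C=C(OCc2ccccc2)CC1C
F3 | step 7 | cis-anti-cis photoadduct with 9-triethylsilyloxy group (2-ketone, 4β-OTBS, 6-OBn) | C[C@]12C(=O)C[C@H](O[Si](C)(C)C(C)(C)C)[C@H]1[C@]3(OCc4ccccc4)CC(C)C(O[Si](CC)(CC)CC)[C@H]23
F4 | step 7 | 9-hydroxy photoadduct (2-ketone, 4β-OTBS, 6-OBn) | C[C@]12C(=O)C[C@H](O[Si](C)(C)C(C)(C)C)[C@H]1[C@]3(OCc4ccccc4)CC(C)C(O)[C@H]23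
F5 | step 13 | tris(trimethylsilyl) derivative of 15 (4β-OSiMe3, C5=C6 and C8=C9 silyl enol ethers, 2α-OTBS) | C[Si](C)(C)OC2=C3[C@@H](O[Si](C)(C)C)C[C@H](O[Si](C)(C)C(C)(C)C)[C@]3(C)CC(O[Si](C)(C)C)=C(C)C2
F6 | step 20 | 4β-hydroxy-4α-isopropenyl-6α-OTES-2α-OTBS-trans-hydroazul-8-ene | CC[Si](CC)(CC)O[C@H]2CC(C)=CC[C@@]3(C)[C@@H](O[Si](C)(C)C(C)(C)C)C[C@@](O)(C(C)=C)[C@H]23
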